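**Retrosynthetic overview**
1. Target 28 ⇐ hexaacetate 27 ⇐ exo- and enantioselective Diels–Alder reaction of flavone diene 19 with 2'-hydroxychalcone 25; the cyclohexene ring and all three stereocentres are made last.
2. 19 ⇐ key disconnection at the O1–C2 bond of ring C (together with C3–prenyl): ynone 16 with a ring-A ortho prenyl ether, closed by a palladium-catalysed cyclisation with O-to-C prenyl transfer.
3. 16 ⇐ ring-A aldehyde 13 + ring-B alkyne 5; both aryl prenyl ethers come from Williamson C–O bond formation, the diene from Suzuki coupling of bromide 8.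
4. 25 ⇐ Claisen–Schmidt condensation of C-prenylated ketone 21 with aldehyde 22.
5. Ring order: rings A and B are bought arenes; ring C (pyranone) is closed in step 11; the cyclohexene ring is formed in step 18.

The facial sense of the VANOL borate in step 18 is to be established on the first run; whichever enantiomer leads to 27 is used and nothing else changes.

**Route**

Step 1
Reactants: 1 2,4-dihydroxybenzaldehyde; 2 prenyl bromide
Product: 3 2-hydroxy-4-(3-methylbut-2-enyloxy)benzaldehyde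
Conditions: K2CO3 (1.0 equiv), acetone, rt to 45 °C
Reagents that add atoms: none
Why: Williamson etherification goes to the 4-OH because the 2-OH is hydrogen-bonded to the aldehyde; this C–O bond is the aryl prenyl ether of the target.

Step 2
Reactants: 3 2-hydroxy-4-(3-methylbut-2-enyloxy)benzaldehyde
Product: 4 4-(3-methylbut-2-enyloxy)-2-(triisopropylsilyloxy)benzaldehyde
Conditions: TIPSCl, imidazole, DMF, rt
Reagents that add atoms: triisopropylsilyl chloride, CC(C)[Si](Cl)(C(C)C)C(C)C
Why: Silylation masks the phenol that would otherwise add to the alkyne later; the TIPS ether is stable to base and is removed without acid.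

Step 3
Reactants: 4 4-(3-methylbut-2-enyloxy)-2-(triisopropylsilyloxy)benzaldehyde
Product: 5 1-ethynyl-4-(3-methylbut-2-enyloxy)-2-(triisopropylsilyloxy)benzene
Conditions: dimethyl (1-diazo-2-oxopropyl)phosphonate, K2CO3, MeOH, 0 °C to rt
Reagents that add atoms: dimethyl (1-diazo-2-oxopropyl)phosphonate, COP(=O)(OC)C(=[N+]=[N-])C(C)=O
Why: Ohira–Bestmann (Seyferth–Gilbert) homologation converts the aryl aldehyde into the terminal alkyne under mild base.

Step 4
Reactants: 6 2,4,6-trihydroxybenzaldehyde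
Product: 7 2-hydroxy-4,6-bis(triisopropylsilyloxy)benzaldehyde
Conditions: TIPSCl (2.1 equiv), imidazole, DMF, 0 °C to rt
Reagents that add atoms: triisopropylsilyl chloride, CC(C)[Si](Cl)(C(C)C)C(C)C
Why: Silylation stops after two groups because the last ortho hydroxyl is locked in a hydrogen bond to the aldehyde; the symmetric substrate gives one product.

Step 5
Reactants: 7 2-hydroxy-4,6-bis(triisopropylsilyloxy)benzaldehyde
Product: 8 3-bromo-2-hydroxy-4,6-bis(triisopropylsilyloxy)benzaldehyde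
Conditions: NBS (1.0 equiv), i-Pr2NH (10 mol%), CH2Cl2, −20 to 0 °C
Reagents that add atoms: N-bromosuccinimide, O=C1CCC(=O)N1Br
Why: Electrophilic aromatic bromination goes ortho to the free phenol, since the only other open position lies between two bulky silyloxy groups; this ties the bromide (later C8) to the oxygen that becomes O1.

Step 6
Reactants: 9 2-methylbut-1-en-3-yne; 10 pinacolborane
Product: 11 (E)-4,4,5,5-tetramethyl-2-(3-methylbuta-1,3-dienyl)-1,3,2-dioxaborolane
Conditions: Cp2Zr(H)Cl (5 mol%), Et3N (10 mol%), neat, 60 °C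
Reagents that add atoms: none
Why: Zirconium-hydride-catalysed syn hydroboration of the terminal alkyne gives the E-alkenyl boronate and leaves the 1,1-disubstituted alkene untouched.

Step 7
Reactants: 8 3-bromo-2-hydroxy-4,6-bis(triisopropylsilyloxy)benzaldehyde; 11 (E)-4,4,5,5-tetramethyl-2-(3-methylbuta-1,3-dienyl)-1,3,2-dioxaborolane
Product: 12 2-hydroxy-3-[(E)-3-methylbuta-1,3-dienyl]-4,6-bis(triisopropylsilyloxy)benzaldehyde
Conditions: Pd(OAc)2 (5 mol%), SPhos (10 mol%), K3PO4, THF/H2O (10:1), 50 °C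
Reagents that add atoms: none
Why: Suzuki–Miyaura coupling installs the diene with retention of E geometry, and it is run before any allyl ether is present on this ring.

Step 8
Reactants: 12 2-hydroxy-3-[(E)-3-methylbuta-1,3-dienyl]-4,6-bis(triisopropylsilyloxy)benzaldehyde; 2 prenyl bromide
Product: 13 3-[(E)-3-methylbuta-1,3-dienyl]-2-(3-methylbut-2-enyloxy)-4,6-bis(triisopropylsilyloxy)benzaldehyde
Conditions: K2CO3, MeCN, 45 °C
Reagents that add atoms: none
Why: Williamson O-prenylation of the acidic ortho-formyl phenol places the prenyl group on the oxygen that will become O1 and will hand the prenyl to C3.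

Step 9
Reactants: 5 1-ethynyl-4-(3-methylbut-2-enyloxy)-2-(triisopropylsilyloxy)benzene; 13 3-[(E)-3-methylbuta-1,3-dienyl]-2-(3-methylbut-2-enyloxy)-4,6-bis(triisopropylsilyloxy)benzaldehyde
Product: 15 1-{3-[(E)-3-methylbuta-1,3-dienyl]-2-(3-methylbut-2-enyloxy)-4,6-bis(triisopropylsilyloxy)phenyl}-3-[4-(3-methylbut-2-enyloxy)-2-(triisopropylsilyloxy)phenyl]prop-2-yn-1-ol (racemic), via lithium acetylide 14 (not isolated)
Conditions: 5, n-BuLi, THF, −78 °C; then 13, −78 to −20 °C; H2O
Reagents that add atoms: none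
Why: 1,2-Addition of the lithium acetylide to the aldehyde joins rings A and B; the new carbinol centre is racemic and is removed in step 10.

Step 10
Reactants: 15 the propargylic alcohol from step 9
Product: 16 1-{3-[(E)-3-methylbuta-1,3-dienyl]-2-(3-methylbut-2-enyloxy)-4,6-bis(triisopropylsilyloxy)phenyl}-3-[4-(3-methylbut-2-enyloxy)-2-(triisopropylsilyloxy)phenyl]prop-2-yn-1-one
Conditions: MnO2 (20 equiv), CH2Cl2, rt; used at once, kept dilute
Reagents that add atoms: none
Why: MnO2 oxidises the benzylic and propargylic alcohol to the ynone under neutral conditions that spare the diene, the prenyl ethers and the silyl ethers.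

Step 11
Reactants: 16 the ortho-prenyloxy aryl ynone from step 10
Product: 17 8-[(E)-3-methylbuta-1,3-dienyl]-3-(3-methylbut-2-enyl)-2-[4-(3-methylbut-2-enyloxy)-2-(triisopropylsilyloxy)phenyl]-5,7-bis(triisopropylsilyloxy)chromen-4-one
Conditions: Pd(PPh3)4 (5 mol%), toluene (0.02 M), 60 °C
Reagents that add atoms: none
Why: Proposed new method: zerovalent palladium ionises the ring-A aryl prenyl ether (a good leaving phenoxide, being ortho to the ynone carbonyl) to a phenoxide/π-prenyl-palladium ion pair; O-realkylation is reversible (this also makes any ionisation of the ring-B prenyl ether degenerate), whereas 6-endo oxa-Michael addition of the phenoxide to the ynone gives an allenolate that the π-prenyl cation traps irreversibly at C3 through its less hindered terminus, so one reagent-free isomerisation forms the O1–C2 bond of ring C and the linear C3–prenyl bond; the closest known reaction type is the zerovalent-palladium-catalysed cyclisation of 2-alkynylphenyl allyl ethers to 3-allylbenzofurans with O-to-C allyl transfer, not yet shown for ynones, for chromone formation or for a prenyl group.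

Step 12
Reactants: 17 the tris(silyl) flavone from step 11
Product: 19 2-[2-acetoxy-4-(3-methylbut-2-enyloxy)phenyl]-8-[(E)-3-methylbuta-1,3-dienyl]-3-(3-methylbut-2-enyl)-4-oxochromene-5,7-diyl diacetate, via flavone triol 18 (not isolated)
Conditions: TBAF (3.3 equiv), THF, 0 °C; then Ac2O (8 equiv), DMAP (10 mol%), 0 °C to rt
Reagents that add atoms: acetic anhydride, CC(=O)OC(C)=O
Why: Fluoride cleaves the three aryl silyl ethers without acid, and the phenoxides (including the normally sluggish chelated 5-O) are acetylated in the same flask.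

Step 13
Reactants: 20 2,4-dihydroxyacetophenone; 2 prenyl bromide
Product: 21 2,4-dihydroxy-3-(3-methylbut-2-enyl)acetophenone
Conditions: KOH (10% aq.), 0 °C to rt
Reagents that add atoms: none
Why: Direct C-alkylation of the resorcinol dianion in water occurs mainly at C3, between the two oxygens (known, modest yield; isomers removed by chromatography).

Step 14
Reactants: 1 2,4-dihydroxybenzaldehyde
Product: 22 2,4-bis(methoxymethoxy)benzaldehyde
Conditions: MOMCl (2.5 equiv), K2CO3, acetone, reflux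
Reagents that add atoms: chloromethyl methyl ether, COCCl
Why: Acetal protection of both phenols keeps the aldehyde electrophilic under the strongly basic aldol conditions.

Step 15
Reactants: 21 2,4-dihydroxy-3-(3-methylbut-2-enyl)acetophenone; 22 2,4-bis(methoxymethoxy)benzaldehyde
Product: 23 (E)-3-[2,4-bis(methoxymethoxy)phenyl]-1-[2,4-dihydroxy-3-(3-methylbut-2-enyl)phenyl]prop-2-en-1-one
Conditions: KOH (50% aq.), EtOH, rt, 36 h
Reagents that add atoms: none
Why: Claisen–Schmidt aldol condensation, with E1cB loss of water giving the E-enone.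

Step 16
Reactants: 23 the bis(MOM) chalcone from step 15
Product: 24 morachalcone A, (E)-1-[2,4-dihydroxy-3-(3-methylbut-2-enyl)phenyl]-3-(2,4-dihydroxyphenyl)prop-2-en-1-one
Conditions: HCl (3 M aq.), MeOH, 50 °C, short reaction time
Reagents that add atoms: none
Why: Acid-catalysed transacetalisation removes both MOM ethers; this molecule has no aryl prenyl ether, and brief exposure spares the C-prenyl group.

Step 17
Reactants: 24 morachalcone A
Product: 25 4-{(E)-3-[4-acetoxy-2-hydroxy-3-(3-methylbut-2-enyl)phenyl]-3-oxoprop-1-enyl}-1,3-phenylene diacetate (morachalcone A triacetate with the 2'-OH free)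
Conditions: Ac2O (3.3 equiv), Et3N, CH2Cl2, 0 °C
Reagents that add atoms: acetic anhydride, CC(=O)OC(C)=O
Why: Selective O-acetylation leaves the 2'-OH, which is hydrogen-bonded to the ketone, free as the boron-binding site for step 18.

Step 18
Reactants: 25 morachalcone A triacetate; 19 flavone diene triacetate
Product: 27 8-[(1S,5R,6S)-6-[4-acetoxy-2-hydroxy-3-(3-methylbut-2-enyl)benzoyl]-5-(2,4-diacetoxyphenyl)-3-methylcyclohex-2-en-1-yl]-2-[2-acetoxy-4-(3-methylbut-2-enyloxy)phenyl]-3-(3-methylbut-2-enyl)-4-oxochromene-5,7-diyl diacetate, via borate chelate 26 (not isolated)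
Conditions: VANOL (1.2 equiv, enantiomer giving the 1S,5R,6S adduct), BH3·THF (1.2 equiv), AcOH (1.2 equiv), THF, rt; then 25; then 19 (1.3 equiv), PhCF3, rt; H2O; SiO2 separation of the exo adduct from the endo isomer
Reagents that add atoms: none
Why: Chiral-borate-promoted Diels–Alder reaction of a 2'-hydroxychalcone: the diene CH2 terminus bonds to the enone β-carbon, suprafacial addition keeps the E-enone substituents trans (C5/C6 of the cyclohexene), exo approach puts the flavone trans to the benzoyl group (C1/C6), and the VANOL wall selects the enone face, setting (1S,5R,6S).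

Step 19
Reactants: 27 the hexaacetate from step 18
Product: 28 8-[(1S,5R,6S)-6-[2,4-dihydroxy-3-(3-methylbut-2-enyl)benzoyl]-5-(2,4-dihydroxyphenyl)-3-methylcyclohex-2-en-1-yl]-5,7-dihydroxy-2-[2-hydroxy-4-(3-methylbut-2-enyloxy)phenyl]-3-(3-methylbut-2-enyl)chromen-4-one (CNP0082413.1)
Conditions: K2CO3 (0.5 equiv), MeOH/THF (1:1), 0 °C to rt; NH4Cl work-up
Reagents that add atoms: none
Why: Base-catalysed methanolysis removes the six aryl acetates without acid, so the aryl prenyl ether, the C-prenyl groups and the three stereocentres are untouched.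

**Compound list**
1 | 2,4-dihydroxybenzaldehyde | O=Cc1ccc(O)cc1O | starting material
2 | prenyl bromide (1-bromo-3-methylbut-2-ene) | CC(C)=CCBr | starting material
3 | 2-hydroxy-4-(3-methylbut-2-enyloxy)benzaldehyde | CC(C)=CCOc1ccc(C=O)c(O)c1 | intermediate
4 | 4-(3-methylbut-2-enyloxy)-2-(triisopropylsilyloxy)benzaldehyde | CC(C)=CCOc1ccc(C=O)c(O[Si](C(C)C)(C(C)C)C(C)C)c1 | intermediate
5 | 1-ethynyl-4-(3-methylbut-2-enyloxy)-2-(triisopropylsilyloxy)benzene | CC(C)=CCOc1ccc(C#C)c(O[Si](C(C)C)(C(C)C)C(C)C)c1 | intermediate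
6 | 2,4,6-trihydroxybenzaldehyde | O=Cc1c(O)cc(O)cc1O | starting material
7 | 2-hydroxy-4,6-bis(triisopropylsilyloxy)benzaldehyde | O=Cc1c(O)cc(O[Si](C(C)C)(C(C)C)C(C)C)cc1O[Si](C(C)C)(C(C)C)C(C)C | intermediate
8 | 3-bromo-2-hydroxy-4,6-bis(triisopropylsilyloxy)benzaldehyde | O=Cc1c(O)c(Br)c(O[Si](C(C)C)(C(C)C)C(C)C)cc1O[Si](C(C)C)(C(C)C)C(C)C | intermediate
9 | 2-methylbut-1-en-3-yne | C=C(C)C#C | starting material
10 | pinacolborane | CC1(C)OBOC1(C)C | starting material
11 | (E)-4,4,5,5-tetramethyl-2-(3-methylbuta-1,3-dienyl)-1,3,2-dioxaborolane | C=C(C)/C=C/B1OC(C)(C)C(C)(C)O1 | intermediate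
12 | 2-hydroxy-3-[(E)-3-methylbuta-1,3-dienyl]-4,6-bis(triisopropylsilyloxy)benzaldehyde | O=Cc1c(O)c(/C=C/C(C)=C)c(O[Si](C(C)C)(C(C)C)C(C)C)cc1O[Si](C(C)C)(C(C)C)C(C)C | intermediate
13 | 3-[(E)-3-methylbuta-1,3-dienyl]-2-(3-methylbut-2-enyloxy)-4,6-bis(triisopropylsilyloxy)benzaldehyde | O=Cc1c(OCC=C(C)C)c(/C=C/C(C)=C)c(O[Si](C(C)C)(C(C)C)C(C)C)cc1O[Si](C(C)C)(C(C)C)C(C)C | intermediate
14 | lithium acetylide of 5 | [Li]C#Cc1ccc(OCC=C(C)C)cc1O[Si](C(C)C)(C(C)C)C(C)C | intermediate (not isolated)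
15 | propargylic alcohol joining rings A and B (racemic carbinol) | OC(C#Cc1ccc(OCC=C(C)C)cc1O[Si](C(C)C)(C(C)C)C(C)C)c1c(OCC=C(C)C)c(/C=C/C(C)=C)c(O[Si](C(C)C)(C(C)C)C(C)C)cc1O[Si](C(C)C)(C(C)C)C(C)C | intermediate
16 | ortho-prenyloxy aryl ynone | O=C(C#Cc1ccc(OCC=C(C)C)cc1O[Si](C(C)C)(C(C)C)C(C)C)c1c(OCC=C(C)C)c(/C=C/C(C)=C)c(O[Si](C(C)C)(C(C)C)C(C)C)cc1O[Si](C(C)C)(C(C)C)C(C)C | intermediate
17 | 8-dienyl-3-prenyl-4'-O-prenyl flavone, 5,7,2'-tris(TIPS ether) | CC(C)=CCOc1ccc(-c2oc3c(/C=C/C(C)=C)c(O[Si](C(C)C)(C(C)C)C(C)C)cc(O[Si](C(C)C)(C(C)C)C(C)C)c3c(=O)c2CC=C(C)C)c(O[Si](C(C)C)(C(C)C)C(C)C)c1 | intermediate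
18 | 5,7-dihydroxy-2-[2-hydroxy-4-(3-methylbut-2-enyloxy)phenyl]-8-[(E)-3-methylbuta-1,3-dienyl]-3-(3-methylbut-2-enyl)chromen-4-one (present as its tetrabutylammonium phenoxide) | CC(C)=CCOc1ccc(-c2oc3c(/C=C/C(C)=C)c(O)cc(O)c3c(=O)c2CC=C(C)C)c(O)c1 | intermediate (not isolated)
19 | flavone diene 5,7,2'-triacetate | CC(C)=CCOc1ccc(-c2oc3c(/C=C/C(C)=C)c(OC(C)=O)cc(OC(C)=O)c3c(=O)c2CC=C(C)C)c(OC(C)=O)c1 | intermediate
20 | 2,4-dihydroxyacetophenone | CC(=O)c1ccc(O)cc1O | starting material
21 | 2,4-dihydroxy-3-(3-methylbut-2-enyl)acetophenone | CC(=O)c1ccc(O)c(CC=C(C)C)c1O | intermediate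
22 | 2,4-bis(methoxymethoxy)benzaldehyde | COCOc1ccc(C=O)c(OCOC)c1 | intermediate
23 | morachalcone A 2,4-bis(MOM) ether | COCOc1ccc(/C=C/C(=O)c2ccc(O)c(CC=C(C)C)c2O)c(OCOC)c1 | intermediate
24 | morachalcone A | Oc1ccc(/C=C/C(=O)c2ccc(O)c(CC=C(C)C)c2O)c(O)c1 | intermediate
25 | morachalcone A triacetate (2'-OH free) | CC(=O)Oc1ccc(/C=C/C(=O)c2ccc(OC(C)=O)c(CC=C(C)C)c2O)c(OC(C)=O)c1 | intermediate
26 | VANOL borate chelate of 25 (boron bound to the 2'-oxygen and the ketone oxygen; axial configuration not expressible in the SMILES) | CC(=O)Oc1ccc2c(c1CC=C(C)C)O[B-]1(Oc3c(c(-c4ccccc4)cc4ccccc34)-c3c(O1)c1ccccc1cc3-c1ccccc1)[O+]=C2/C=C/c1ccc(OC(C)=O)cc1OC(C)=O | intermediate (not isolated)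
27 | (1S,5R,6S) all-trans Diels–Alder adduct, hexaacetate | CC(C)=CCOc1ccc(-c2oc3c([C@H]4C=C(C)C[C@@H](c5ccc(OC(C)=O)cc5OC(C)=O)[C@@H]4C(=O)c4ccc(OC(C)=O)c(CC=C(C)C)c4O)c(OC(C)=O)cc(OC(C)=O)c3c(=O)c2CC=C(C)C)c(OC(C)=O)c1 | intermediate
28 | CNP0082413.1 (4'-O-prenyl ether of the kuwanon H skeleton) | CC(C)=CCOc1ccc(-c2oc3c([C@H]4C=C(C)C[C@@H](c5ccc(O)cc5O)[C@@H]4C(=O)c4ccc(O)c(CC=C(C)C)c4O)c(O)cc(O)c3c(=O)c2CC=C(C)C)c(O)c1 | target

**Step count**
Total: 19 steps. Longest linear sequence: 10 steps (4, 5, 7, 8, 9, 10, 11, 12, 18, 19, starting from 6).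

**Three steps most likely to fail**

Step 11 (the proposed new cyclisation). Possible failures are loss of the prenyl group as isoprene to give the 3-unsubstituted flavone, prenyl crossover involving the ring-B ether, and 5-exo closure to an aurone. The fallback uses known chemistry, sets out from 12 (with acetylide 14) and comes back at 17. Aldehyde 12 is treated with 2.2 equiv of 14 (the first equivalent deprotonates the phenol) to give the phenolic propargylic alcohol F1. MnO2 oxidises it to the ortho-hydroxyaryl ynone F2. K2CO3 in acetone closes F2 by 6-endo oxa-Michael addition to the 3-unsubstituted flavone F3. LiN(i-Pr)2 in THF at −78 °C lithiates C3 of F3, and alkylation with 2 gives 17.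

Step 18 (exo and facial selectivity of the cycloaddition). The borate may give mainly the endo adduct or low enantioselectivity. The fallback sets out from 19 and 25 and comes back at 27, replacing asymmetric induction by resolution. The two partners are combined over Ag nanoparticles on SiO2 in CH2Cl2 at 50 °C to give racemic adducts; the endo pair is removed on silica gel, and the exo racemate is separated on a chiral stationary phase into 27 and its discarded mirror-image hexaacetate F4.

Step 13 (direct C-prenylation). The yield is low and O- and 5-C-prenyl isomers form. The fallback sets out from 20 and comes back at 21. Ketone 20 is O-alkylated at the 4-OH with 3-chloro-3-methylbut-1-yne (K2CO3, KI, CuI cat., acetone) to the 1,1-dimethylpropargyl ether F5. Semi-hydrogenation (H2, Pd/CaCO3 poisoned with Pb(OAc)2, quinoline) gives the 1,1-dimethylallyl ether F6. Aromatic Claisen rearrangement (N,N-diethylaniline, 190 °C) moves the group to C3 with allyl inversion, giving the linear prenyl group of 21.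

Further compounds
F1 | step 11 | 1-{2-hydroxy-3-[(E)-3-methylbuta-1,3-dienyl]-4,6-bis(triisopropylsilyloxy)phenyl}-3-[4-(3-methylbut-2-enyloxy)-2-(triisopropylsilyloxy)phenyl]prop-2-yn-1-ol (racemic) | OC(C#Cc1ccc(OCC=C(C)C)cc1O[Si](C(C)C)(C(C)C)C(C)C)c1c(O)c(/C=C/C(C)=C)c(O[Si](C(C)C)(C(C)C)C(C)C)cc1O[Si](C(C)C)(C(C)C)C(C)C
F2 | step 11 | 1-{2-hydroxy-3-[(E)-3-methylbuta-1,3-dienyl]-4,6-bis(triisopropylsilyloxy)phenyl}-3-[4-(3-methylbut-2-enyloxy)-2-(triisopropylsilyloxy)phenyl]prop-2-yn-1-one | O=C(C#Cc1ccc(OCC=C(C)C)cc1O[Si](C(C)C)(C(C)C)C(C)C)c1c(O)c(/C=C/C(C)=C)c(O[Si](C(C)C)(C(C)C)C(C)C)cc1O[Si](C(C)C)(C(C)C)C(C)C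
F3 | step 11 | 8-[(E)-3-methylbuta-1,3-dienyl]-2-[4-(3-methylbut-2-enyloxy)-2-(triisopropylsilyloxy)phenyl]-5,7-bis(triisopropylsilyloxy)chromen-4-one | CC(C)=CCOc1ccc(-c2cc(=O)c3c(O[Si](C(C)C)(C(C)C)C(C)C)cc(O[Si](C(C)C)(C(C)C)C(C)C)c(/C=C/C(C)=C)c3o2)c(O[Si](C(C)C)(C(C)C)C(C)C)c1
F4 | step 18 | (1R,5S,6R) mirror image of hexaacetate 27 | CC(C)=CCOc1ccc(-c2oc3c([C@@H]4C=C(C)C[C@H](c5ccc(OC(C)=O)cc5OC(C)=O)[C@H]4C(=O)c4ccc(OC(C)=O)c(CC=C(C)C)c4O)c(OC(C)=O)cc(OC(C)=O)c3c(=O)c2CC=C(C)C)c(OC(C)=O)c1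
F5 | step 13 | 1-[2-hydroxy-4-(2-methylbut-3-yn-2-yloxy)phenyl]ethanone | CC(=O)c1ccc(OC(C)(C)C#C)cc1O
F6 | step 13 | 1-[2-hydroxy-4-(2-methylbut-3-en-2-yloxy)phenyl]ethanone | CC(=O)c1ccc(OC(C)(C)C=C)cc1O
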